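**Retrosynthetic overview**
1. Ring labels: ring A = 3,5-dioxygenated ring (C1 bears the CH2CH2 bridge, C2 and C6 are ortho to it), ring B = catechol ring, ring C = dihydropyran ring of the chroman.
2. Ring C is the only ring that is built, and it is closed last: the O–CMe2 bond forms by acid-catalysed 6-endo opening of an (R)-epoxide by the neighbouring ring A phenol.
3. The (R)-epoxide (the only stereocentre) comes from Shi epoxidation of one of two equivalent prenyl groups of a C2,C6-diprenyl bibenzyl.
4. Both prenyl groups come from a ring A 2,6-dibromide by twofold Negishi coupling; the dibromide comes from NBS bromination of tetra-TBS dihydropiceatannol.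
5. Rings A and B and the bridge are bought as piceatannol (then hydrogenation and silylation).

Assumption: piceatannol is taken as the commercial starting material, and the ee of the Shi step (typically above 90 %) is raised to a single enantiomer by recrystallisation or chiral HPLC of the final product.

Abbreviations: TBS = tert-butyldimethylsilyl; TBSO = TBS-oxy; prenyl = 3-methylbut-2-enyl; CSA = camphorsulfonic acid; CPhos = 2-dicyclohexylphosphino-2′,6′-bis(dimethylamino)biphenyl.

**Route**

Step 1
Reactants: 1 piceatannol [(E)-4-[2-(3,5-dihydroxyphenyl)ethenyl]benzene-1,2-diol]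
Product: 2 dihydropiceatannol [4-[2-(3,5-dihydroxyphenyl)ethyl]benzene-1,2-diol]
Conditions: H2 (1 atm), 10 % Pd/C, EtOH, rt
Reagents that add atoms: none
Why: Heterogeneous catalytic hydrogenation saturates the stilbene C=C while the phenolic rings stay intact, and it is done now because no prenyl group is yet present.

Step 2
Reactants: 2 dihydropiceatannol
Product: 3 tetra-TBS dihydropiceatannol [1,2-bis(TBSO)-4-{2-[3,5-bis(TBSO)phenyl]ethyl}benzene]
Conditions: TBSCl (5 equiv), imidazole (10 equiv), DMF, rt
Reagents that add atoms: TBSCl, CC(C)(C)[Si](C)(C)Cl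
Why: Imidazole-mediated O-silylation masks all four phenols as silyl ethers that tolerate NBS, organozinc reagents and the basic oxidising medium of the Shi step, and that fall off together with fluoride at the end.

Step 3
Reactants: 3 tetra-TBS dihydropiceatannol
Product: 5 ring A 2,6-dibromide [2,4-dibromo-1,5-bis(TBSO)-3-{2-[3,4-bis(TBSO)phenyl]ethyl}benzene], via ring A monobromide 4 (not isolated)
Conditions: NBS (2.05 equiv), MeCN/CH2Cl2, −20 → 0 °C, dark
Reagents that add atoms: NBS, O=C1CCC(=O)N1Br
Why: Electrophilic aromatic substitution goes to the two ring A positions that are para to one silyloxy group and ortho to the other (the position between the two OTBS groups is shielded), and ring B reacts more slowly because each of its free positions is activated by only one oxygen.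

Step 4
Reactants: 5 ring A 2,6-dibromide
Product: 7 diprenyl arene [2,4-diprenyl-1,5-bis(TBSO)-3-{2-[3,4-bis(TBSO)phenyl]ethyl}benzene], via bromo prenyl arene 6 (not isolated)
Conditions: prenylzinc bromide (3 equiv; prepared from prenyl bromide, Zn dust, LiCl, THF, 0 °C), Pd(OAc)2 (5 mol %), CPhos (10 mol %), THF, rt → 40 °C
Reagents that add atoms: prenylzinc bromide, CC(C)=CC[Zn]Br, made in the flask from prenyl bromide (1-bromo-3-methylbut-2-ene), CC(C)=CCBr
Why: Twofold Negishi cross-coupling, in which the bulky electron-rich biarylphosphine lets the hindered aryl bromide add oxidatively to zerovalent palladium and steers reductive elimination to the unsubstituted allyl terminus, so the linear prenyl group is formed and the silyl ethers are untouched.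

Step 5
Reactants: 7 diprenyl arene
Product: 8 (R)-mono-epoxide [7 in which one prenyl group has become a [(2R)-3,3-dimethyloxiran-2-yl]methyl group]
Conditions: D-fructose-derived Shi ketone (1,2:4,5-di-O-isopropylidene-β-D-erythro-2,3-hexodiulo-2,6-pyranose, 30 mol %), KHSO5 (as 2KHSO5·KHSO4·K2SO4, ca. 1.1 equiv, slow addition), K2CO3, Bu4NHSO4 (cat.), aq. Na2B4O7 buffer, MeCN/CH2(OMe)2, 0 °C, stopped at ca. 40 % conversion of the alkene groups; recovered 7 recycled
Reagents that add atoms: potassium peroxymonosulfate KHSO5, [K+].[O-]S(=O)(=O)OO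
Why: Shi asymmetric epoxidation, in which the dioxirane of the D-fructose-derived ketone transfers oxygen through a spiro transition state to the face of the trisubstituted alkene that gives the (R)-epoxide, while stopping at partial conversion makes the mono-epoxide the main product of the two equivalent (homotopic) prenyl groups.

Step 6
Reactants: 8 (R)-mono-epoxide
Product: 10 (3R)-5-[2-(3,4-dihydroxyphenyl)ethyl]-2,2-dimethyl-6-(3-methylbut-2-enyl)-3,4-dihydro-2H-chromene-3,7-diol (target), via epoxy tetraol 9 (not isolated)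
Conditions: Bu4NF (4.4 equiv), AcOH (5 equiv), THF, 0 °C → rt; extractive work-up; then CSA (10 mol %), CH2Cl2/THF, 0 °C, under argon
Reagents that add atoms: none
Why: Fluoride desilylation buffered with AcOH keeps the phenols protonated so that no phenoxide can close the five-membered ring, and the following Brønsted acid-catalysed 6-endo epoxide opening (intramolecular etherification at the tertiary carbon, Markovnikov sense) by the only ortho phenol breaks the epoxide O–CMe2 bond and leaves the (R)-carbinol centre untouched.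

**Compound list**
1 | piceatannol, (E)-4-[2-(3,5-dihydroxyphenyl)ethenyl]benzene-1,2-diol | Oc1cc(O)cc(/C=C/c2ccc(O)c(O)c2)c1 | starting material
2 | dihydropiceatannol, 4-[2-(3,5-dihydroxyphenyl)ethyl]benzene-1,2-diol | Oc1cc(O)cc(CCc2ccc(O)c(O)c2)c1 | intermediate
3 | tetra-TBS dihydropiceatannol, 1,2-bis(TBSO)-4-{2-[3,5-bis(TBSO)phenyl]ethyl}benzene | CC(C)(C)[Si](C)(C)Oc1cc(O[Si](C)(C)C(C)(C)C)cc(CCc2ccc(O[Si](C)(C)C(C)(C)C)c(O[Si](C)(C)C(C)(C)C)c2)c1 | intermediate
4 | ring A monobromide, 2-bromo-1,5-bis(TBSO)-3-{2-[3,4-bis(TBSO)phenyl]ethyl}benzene | CC(C)(C)[Si](C)(C)Oc1cc(O[Si](C)(C)C(C)(C)C)c(Br)c(CCc2ccc(O[Si](C)(C)C(C)(C)C)c(O[Si](C)(C)C(C)(C)C)c2)c1 | intermediate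
5 | ring A 2,6-dibromide, 2,4-dibromo-1,5-bis(TBSO)-3-{2-[3,4-bis(TBSO)phenyl]ethyl}benzene | CC(C)(C)[Si](C)(C)Oc1cc(O[Si](C)(C)C(C)(C)C)c(Br)c(CCc2ccc(O[Si](C)(C)C(C)(C)C)c(O[Si](C)(C)C(C)(C)C)c2)c1Br | intermediate
6 | bromo prenyl arene, 2-bromo-4-prenyl-1,5-bis(TBSO)-3-{2-[3,4-bis(TBSO)phenyl]ethyl}benzene | CC(C)=CCc1c(O[Si](C)(C)C(C)(C)C)cc(O[Si](C)(C)C(C)(C)C)c(Br)c1CCc1ccc(O[Si](C)(C)C(C)(C)C)c(O[Si](C)(C)C(C)(C)C)c1 | intermediate
7 | diprenyl arene, 2,4-diprenyl-1,5-bis(TBSO)-3-{2-[3,4-bis(TBSO)phenyl]ethyl}benzene | CC(C)=CCc1c(O[Si](C)(C)C(C)(C)C)cc(O[Si](C)(C)C(C)(C)C)c(CC=C(C)C)c1CCc1ccc(O[Si](C)(C)C(C)(C)C)c(O[Si](C)(C)C(C)(C)C)c1 | intermediate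
8 | (R)-mono-epoxide, 7 with one prenyl converted into [(2R)-3,3-dimethyloxiran-2-yl]methyl | CC(C)=CCc1c(O[Si](C)(C)C(C)(C)C)cc(O[Si](C)(C)C(C)(C)C)c(C[C@H]2OC2(C)C)c1CCc1ccc(O[Si](C)(C)C(C)(C)C)c(O[Si](C)(C)C(C)(C)C)c1 | intermediate
9 | epoxy tetraol, 8 with all four TBS groups replaced by H, (R) | CC(C)=CCc1c(O)cc(O)c(C[C@H]2OC2(C)C)c1CCc1ccc(O)c(O)c1 | intermediate
10 | (3R)-5-[2-(3,4-dihydroxyphenyl)ethyl]-2,2-dimethyl-6-(3-methylbut-2-enyl)-3,4-dihydro-2H-chromene-3,7-diol | CC(C)=CCc1c(O)cc2c(c1CCc1ccc(O)c(O)c1)C[C@@H](O)C(C)(C)O2 | target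

**Totals**
Total step count: 6. Longest linear sequence: 6 steps (1 → 2 → 3 → 5 → 7 → 8 → 10).

**Three steps most likely to fail**

Step 4 (twofold Negishi coupling at bromides flanked by OTBS and the benzylic chain; incomplete coupling or branched prenyl isomer). The fallback replaces palladium coupling by aryllithium/copper allylation. That needs methoxymethyl ethers, because ortho-lithiated aryl silyl ethers suffer O→C silyl migration. It sets out from 2: MOMCl and i-Pr2NEt in CH2Cl2 give the tetrakis(methoxymethyl) ether F1. NBS in MeCN gives the ring A 2,6-dibromide F2. Twofold bromine–lithium exchange with t-BuLi in THF at −78 °C, transmetalation with CuBr·SMe2 and alkylation with prenyl bromide give the diprenyl tetrakis(methoxymethyl) ether F3. HCl in MeOH frees the diprenyl tetraol F4. TBSCl and imidazole in DMF then return to the route at 7.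

Step 5 (statistical mono-epoxidation; at best about 45 % of 8 per pass, with bis-epoxide as waste). The fallback differentiates the two ortho positions by halogen instead of by statistics. It sets out from 3: 1.0 equiv NBS gives the monobromide 4, now isolated. NIS with catalytic CF3CO2H in MeCN iodinates the second ortho position to give the bromo iodide F5. A Negishi coupling at rt with 1.1 equiv prenylzinc bromide (Pd(OAc)2, CPhos) reacts only at the carbon–iodine bond and gives 6, now isolated. Shi epoxidation of its single alkene, run to full conversion, gives the bromo epoxide F6. A second Negishi coupling with prenylzinc bromide at the carbon–bromine bond comes back to the route at 8.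

Step 6 (phenoxide-driven 5-exo closure during desilylation, imperfect 6-endo selectivity, and an air- and acid-sensitive free polyphenol under CSA). The fallback reverses the order of ring closure and deprotection, so that no free phenol or phenoxide ever meets the epoxide. It sets out from 8: BF3·OEt2 in CH2Cl2 at −78 °C opens the epoxide at the tertiary carbon with the neighbouring aryl silyl ether oxygen as internal nucleophile. That oxygen loses its silyl group as the fluoride, giving the tris-TBS chromanol F7. Bu4NF/AcOH in THF then removes the three remaining aryl silyl groups and comes back to the route at 10.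

**Further compounds**
F1 | step 4 | tetrakis(methoxymethyl) ether of 2, 1,2-bis(methoxymethoxy)-4-{2-[3,5-bis(methoxymethoxy)phenyl]ethyl}benzene | COCOc1cc(OCOC)cc(CCc2ccc(OCOC)c(OCOC)c2)c1
F2 | step 4 | ring A 2,6-dibromide of F1 | COCOc1cc(OCOC)c(Br)c(CCc2ccc(OCOC)c(OCOC)c2)c1Br
F3 | step 4 | ring A 2,6-diprenyl tetrakis(methoxymethyl) ether | CC(C)=CCc1c(OCOC)cc(OCOC)c(CC=C(C)C)c1CCc1ccc(OCOC)c(OCOC)c1
F4 | step 4 | diprenyl tetraol, 4-{2-[3,5-dihydroxy-2,6-diprenylphenyl]ethyl}benzene-1,2-diol | CC(C)=CCc1c(O)cc(O)c(CC=C(C)C)c1CCc1ccc(O)c(O)c1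
F5 | step 5 | ring A 2-bromo-6-iodo derivative of 3 | CC(C)(C)[Si](C)(C)Oc1cc(O[Si](C)(C)C(C)(C)C)c(Br)c(CCc2ccc(O[Si](C)(C)C(C)(C)C)c(O[Si](C)(C)C(C)(C)C)c2)c1I
F6 | step 5 | bromo epoxide, 6 with the prenyl group converted into [(2R)-3,3-dimethyloxiran-2-yl]methyl | Brc1c(O[Si](C)(C)C(C)(C)C)cc(O[Si](C)(C)C(C)(C)C)c(C[C@H]2OC2(C)C)c1CCc1ccc(O[Si](C)(C)C(C)(C)C)c(O[Si](C)(C)C(C)(C)C)c1
F7 | step 6 | tris-TBS chromanol, (3R)-7-(TBSO)-5-{2-[3,4-bis(TBSO)phenyl]ethyl}-2,2-dimethyl-6-prenylchroman-3-ol | CC(C)=CCc1c(O[Si](C)(C)C(C)(C)C)cc2c(c1CCc1ccc(O[Si](C)(C)C(C)(C)C)c(O[Si](C)(C)C(C)(C)C)c1)C[C@@H](O)C(C)(C)O2
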